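**Plan**
1. Numbering (longipinane): C1(=O)–C2=C3(CH3)–C4–C5–C11 is the cyclohexenone, C4–C5–C11–C10 the cyclobutane, C4–C5–C6–C7–C8–C9–C10 the seven-membered ring (C6: CH3 and C13H2–O-angeloyl; C7–OAc; C9–O-senecioyl; C10–CH3).
2. Retrosynthetic cuts, in order: the C13–O ester and the C3–CH3 bond; then both bonds of C11 to C1 and C5 with C1–C5 rejoined, so that C11 leaves the cyclohexenone, which shrinks to a cyclopentenone cis-fused to the cycloheptane while the cyclobutane opens; then C4–C10, C7–C8 and C5–C6.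
3. Enabling feature: C11 is the α-carbon between the C1 ketone and C5, belongs to both the cyclobutane and the enone ring, and sits on quaternary C10 next to ring-fusion carbon C4; a diazo carbon on C10 can therefore reach C1=O of the cyclopentenone and then take over C5 (one-carbon insertion).
4. Forward order: purchased cyclopentene → temporary bridged lactone (controls C6) → seven-membered ring by intramolecular Pd allylation → oxidation at C1 → insertion of C11, which closes the cyclobutane and, as the last ring, the cyclohexenone; then C3 methyl and the angelate.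
5. Stereochemistry: C5 from the enzymatically made (1S,4R)-monoacetate; C6 by exo alkylation of the lactone; C7 by chelation-controlled aldol; C4 by double inversion at Pd; C10 by convex-face methylation; C9 by Evans–Tishchenko reduction; C11 by the cage.

Key step: step 17

Remark (assumption): 4-methoxybenzyl chloromethyl ether and S-ethyl 3-oxobutanethioate are taken as purchasable; names from compound 14 on use the target numbering of the plan; the C1 carbinol of 19 and C3 of 25 are epimer mixtures that the following step erases. PMB = 4-methoxybenzyl.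

**Step 1**
Reactants: 1 (1S,4R)-cis-4-acetoxycyclopent-2-en-1-ol; 2 2,2,5-trimethyl-1,3-dioxane-4,6-dione (methyl Meldrum's acid)
Product: 3 5-[(1R,4S)-4-hydroxycyclopent-2-en-1-yl]-2,2,5-trimethyl-1,3-dioxane-4,6-dione
Conditions: Pd(PPh3)4 (3 mol%), Et3N (1.1 equiv), THF, 50 °C
Reagents that add atoms: none
Why: Tsuji–Trost allylic alkylation of the allylic acetate by the soft carbon acid should occur at the acetoxy carbon with net retention (double inversion), so the future C5–C6 bond forms cis to the remaining hydroxyl and C5 takes its configuration from the monoacetate.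

**Step 2**
Reactants: 3 5-[(1R,4S)-4-hydroxycyclopent-2-en-1-yl]-2,2,5-trimethyl-1,3-dioxane-4,6-dione
Product: 5 (1S,5R)-4-methyl-2-oxabicyclo[3.2.1]oct-6-en-3-one (C4 epimers), via α-carboxy lactone 4 (not isolated)
Conditions: pyridine (cat.), xylenes, 140 °C
Reagents that add atoms: none
Why: Intramolecular alcoholysis of the Meldrum's acid by the cis hydroxyl expels acetone to give malonic half-acid lactone 4, which should decarboxylate thermally to the bridged δ-lactone (only the cis-1,3 isomer can lactonise; the α-centre is reset in step 3).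

**Step 3**
Reactants: 5 (1S,5R)-4-methyl-2-oxabicyclo[3.2.1]oct-6-en-3-one
Product: 6 (1S,4S,5R)-4-{[(4-methoxybenzyl)oxy]methyl}-4-methyl-2-oxabicyclo[3.2.1]oct-6-en-3-one
Conditions: LDA, THF, −78 °C; then PMBOCH2Cl, −78 → −40 °C
Reagents that add atoms: 4-methoxybenzyl chloromethyl ether, COc1ccc(COCCl)cc1
Why: Lactone enolate alkylation in which the α-chloro ether should attack the planar enolate from the exo face of the bicyclo[3.2.1] lactone, anti to the C=C bridge, which sets quaternary C6 with the CH2OPMB arm on the side required later and the methyl equatorial.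

**Step 4**
Reactants: 6 (1S,4S,5R)-4-{[(4-methoxybenzyl)oxy]methyl}-4-methyl-2-oxabicyclo[3.2.1]oct-6-en-3-one
Product: 7 (2S)-2-[(1R,4S)-4-hydroxycyclopent-2-en-1-yl]-N-methoxy-3-[(4-methoxybenzyl)oxy]-N,2-dimethylpropanamide
Conditions: MeNH(OMe)·HCl, AlMe3, CH2Cl2, 0 → 40 °C; Rochelle salt work-up
Reagents that add atoms: N,O-dimethylhydroxylamine hydrochloride, CNOC.Cl
Why: Weinreb aminolysis with the dimethylaluminium amide should open the strained bridged lactone without touching C6 and free the allylic hydroxyl cis to the side chain.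

**Step 5**
Reactants: 7 (2S)-2-[(1R,4S)-4-hydroxycyclopent-2-en-1-yl]-N-methoxy-3-[(4-methoxybenzyl)oxy]-N,2-dimethylpropanamide
Product: 8 (1S,4R)-4-{(2S)-1-[methoxy(methyl)amino]-3-[(4-methoxybenzyl)oxy]-2-methyl-1-oxopropan-2-yl}cyclopent-2-en-1-yl methyl carbonate
Conditions: ClCO2Me, pyridine, DMAP (cat.), CH2Cl2, 0 °C
Reagents that add atoms: methyl chloroformate, COC(Cl)=O
Why: Acylation of the secondary allylic alcohol installs the carbonate leaving group for the later π-allyl step and blocks relactonisation once the aldehyde is made.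

**Step 6**
Reactants: 8 (1S,4R)-4-{(2S)-1-[methoxy(methyl)amino]-3-[(4-methoxybenzyl)oxy]-2-methyl-1-oxopropan-2-yl}cyclopent-2-en-1-yl methyl carbonate
Product: 9 (1S,4R)-4-{(2S)-1-[(4-methoxybenzyl)oxy]-2-methyl-3-oxopropan-2-yl}cyclopent-2-en-1-yl methyl carbonate
Conditions: DIBAL-H, THF, −78 °C; Rochelle salt
Reagents that add atoms: none
Why: Weinreb amide reduction stops at the aldehyde through the chelated tetrahedral intermediate and should be faster than attack on the carbonate at −78 °C; the α-quaternary aldehyde cannot epimerise.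

**Step 7**
Reactants: 10 S-ethyl 3-oxobutanethioate
Product: 12 1-(ethylsulfanyl)-1,3-bis(trimethylsilyloxy)buta-1,3-diene, via mono-silyl enol ether 11 (not isolated)
Conditions: Et3N, TMSCl, hexane, rt; then LDA, THF, −78 °C, TMSCl
Reagents that add atoms: chlorotrimethylsilane, C[Si](C)(C)Cl
Why: Two-stage O-silylation of the β-keto thioester (standard preparation of 1,3-bis(silyl enol ethers)) should give the γ-nucleophilic diene.

**Step 8**
Reactants: 9 (1S,4R)-4-{(2S)-1-[(4-methoxybenzyl)oxy]-2-methyl-3-oxopropan-2-yl}cyclopent-2-en-1-yl methyl carbonate; 12 1-(ethylsulfanyl)-1,3-bis(trimethylsilyloxy)buta-1,3-diene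
Product: 13 S-ethyl (5R,6S)-5-hydroxy-6-{(1R,4S)-4-[(methoxycarbonyl)oxy]cyclopent-2-en-1-yl}-7-[(4-methoxybenzyl)oxy]-6-methyl-3-oxoheptanethioate
Conditions: TiCl4 (1.05 equiv), CH2Cl2, −78 °C; then 12; aq. NaHCO3
Reagents that add atoms: none
Why: Vinylogous Mukaiyama aldol at the γ-carbon of the diene under chelation control, in which TiCl4 ties the aldehyde oxygen to the PMB ether oxygen and the nucleophile should attack the chelate past the methyl group, anti to the cyclopentenyl group, which sets C7.

**Step 9**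
Reactants: 13 S-ethyl (5R,6S)-5-hydroxy-6-{(1R,4S)-4-[(methoxycarbonyl)oxy]cyclopent-2-en-1-yl}-7-[(4-methoxybenzyl)oxy]-6-methyl-3-oxoheptanethioate
Product: 14 cis-fused bicyclic β-keto thioester (C2=C3 alkene; C7–OH; C9 ketone; C10–H bearing C(O)SEt)
Conditions: Pd2(dba)3·CHCl3 (2.5 mol%), dppe (6 mol%), THF (0.01 M), 50 °C
Reagents that add atoms: none
Why: Intramolecular Tsuji–Trost alkylation in which the carbonate ionises anti to Pd, the released methoxide deprotonates the β-keto thioester and the enolate should attack C4 anti to Pd on the face of its own tether, closing the seven-membered ring cis-fused (C4 by double inversion) and moving the alkene to C2=C3.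

**Step 10**
Reactants: 14 cis-fused bicyclic β-keto thioester
Product: 15 C10-methylated β-keto thioester (CH3 cis to H4; C(O)SEt on the cyclopentene side)
Conditions: MeI, K2CO3, acetone, rt
Reagents that add atoms: iodomethane, CI
Why: C-alkylation of the doubly activated C10, where MeI should approach the planar enolate from the convex face of the cis-fused bicycle, anti to the C4–C3 bond, which sets quaternary C10 with the future C11 carbon on the cyclopentene side.

**Step 11**
Reactants: 15 C10-methylated β-keto thioester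
Product: 16 7-O-acetyl-9-hydroxy thioester (7,9-anti)
Conditions: SmI2 (30 mol%), MeCHO (8 equiv), THF, −10 °C
Reagents that add atoms: acetaldehyde, CC=O
Why: Evans–Tishchenko reduction in which the samarium-bound hemiacetal of the C7 hydroxyl delivers hydride intramolecularly to the C9 ketone, which should give the 7,9-anti relationship and place the acetate on O7 while leaving O9 free.

**Step 12**
Reactants: 16 7-O-acetyl-9-hydroxy thioester
Product: 17 7-O-acetyl-9-O-senecioyl thioester
Conditions: 3-methylbut-2-enoyl chloride, pyridine, DMAP, CH2Cl2, 0 °C → rt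
Reagents that add atoms: 3-methylbut-2-enoyl chloride, CC(C)=CC(Cl)=O
Why: DMAP-catalysed acylation of the only free hydroxyl installs the senecioate at O9.

**Step 13**
Reactants: 17 7-O-acetyl-9-O-senecioyl thioester
Product: 18 C11 aldehyde (C2=C3 alkene retained)
Conditions: Et3SiH, 10% Pd/C, acetone, rt
Reagents that add atoms: none
Why: Fukuyama reduction (Pd insertion into the C–S bond, then hydride transfer from the silane) should convert the thioester into the aldehyde under neutral aprotic conditions that spare acetate, enoate and PMB ether.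

**Step 14**
Reactants: 18 C11 aldehyde
Product: 19 C1 allylic alcohol of 18 (C1 epimers)
Conditions: SeO2 (0.5 equiv), t-BuOOH (3 equiv), CH2Cl2, rt
Reagents that add atoms: selenium dioxide, O=[Se]=O; tert-butyl hydroperoxide, CC(C)(C)OO
Why: Riley-type allylic hydroxylation (ene reaction, then [2,3]-shift) should oxidise the allylic CH2 at C1 without allylic transposition, because the tertiary allylic C4–H beside quaternary C10 is shielded and the enoate methyls are deactivated.

**Step 15**
Reactants: 19 C1 allylic alcohol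
Product: 20 enone aldehyde (C1 ketone conjugated with C2=C3; C11 aldehyde on C10)
Conditions: Dess–Martin periodinane, NaHCO3, CH2Cl2, 0 °C
Reagents that add atoms: none
Why: Dess–Martin oxidation of the allylic alcohol gives the cyclopentenone without over-oxidising the non-enolisable aldehyde.

**Step 16**
Reactants: 20 enone aldehyde
Product: 21 (E)-N-tosylhydrazone of 20 at C11
Conditions: TsNHNH2, THF, rt
Reagents that add atoms: 4-methylbenzenesulfonohydrazide, Cc1ccc(cc1)S(=O)(=O)NN
Why: Hydrazone condensation should be selective because an aldehyde reacts with a sulfonyl hydrazide much faster than the conjugated ketone.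

**Step 17**
Reactants: 21 (E)-N-tosylhydrazone of 20
Product: 24 13-O-PMB ether of 7-acetoxy-13-hydroxy-9-senecioyloxy-12-norlongipin-2-en-1-one, via diazoalkane 22 (not isolated), via diazonium alkoxide 23 (not isolated)
Conditions: NaH (1.05 equiv), THF, 0 °C; then BnEt3NCl (10 mol%), 1,4-dioxane, 50–60 °C
Reagents that add atoms: none
Why: Proposed new method: deprotonated 21 loses sulfinate to give diazoalkane 22 (Bamford–Stevens), whose carbon C11 adds to the C1 carbonyl (5-exo-trig, closing the transient ring C11–C1–C5–C4–C10 of a 1-oxidonorbornene) to give diazonium alkoxide 23, and the C1–C5 bond, antiperiplanar to C11–N2+, then shifts to C11 as N2 leaves, a Tiffeneau–Demjanov/Büchner–Curtius–Schlotterbeck-type one-carbon insertion. The closest known reactions are intramolecular diazoalkyl–ketone ring enlargements to bridged ketones and Lewis-acid diazoalkane homologation of cycloalkanones; contraction of a norbornyl frame to a bicyclo[3.1.1]heptenone in this way is not precedented, but C=O formation and N2 loss should outweigh the added strain. The shift closes the cyclobutane C4–C5–C11–C10 by ring contraction and, in the same event, expands the cyclopentenone to the cyclohexenone C1–C2–C3–C4–C5–C11 by insertion of C11 between C1 and C5. C11, the only new stereocentre that is kept, is fixed by the cage (it must bridge C1, C5 and C10 on the face of the five-membered ring that carries C10), and C5 migrates with retention. The step needs migration of C5 instead of vinyl carbon C2 and addition to C=O instead of C=C: in 23 the exo site at C11 is blocked by the C6 substituents of the seven-membered ring, so N2+ is endo and antiperiplanar to C1–C5 only, the bridgehead oxygen is gauche to N2+ (no epoxide), and the short tether through C10 makes attack on C3 a four-membered closure.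

**Step 18**
Reactants: 24 13-O-PMB ether of 7-acetoxy-13-hydroxy-9-senecioyloxy-12-norlongipin-2-en-1-one
Product: 25 C1 trimethylsilyl enol ether of the 3-methyl ketone (C3 epimers)
Conditions: Me2CuLi, TMSCl, THF, −78 °C
Reagents that add atoms: lithium dimethylcuprate, [Li+].C[Cu-]C; chlorotrimethylsilane, C[Si](C)(C)Cl
Why: Conjugate addition of the Gilman reagent to the strained bicyclo[3.1.1]heptenone with silyl trapping of the enolate should deliver the C3 methyl and a regiodefined enol ether, the esters being inert at −78 °C.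

**Step 19**
Reactants: 25 C1 trimethylsilyl enol ether
Product: 26 13-O-PMB ether of 7-acetoxy-13-hydroxy-9-senecioyloxylongipin-2-en-1-one
Conditions: Pd(OAc)2 (1.05 equiv), MeCN, rt
Reagents that add atoms: none
Why: Saegusa–Ito oxidation of the silyl enol ether should restore the enone, now with the C3 methyl, since β-hydride elimination can only occur toward C3 (C11 is a bridgehead).

**Step 20**
Reactants: 26 13-O-PMB ether of 7-acetoxy-13-hydroxy-9-senecioyloxylongipin-2-en-1-one
Product: 27 7-acetoxy-13-hydroxy-9-senecioyloxylongipin-2-en-1-one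
Conditions: DDQ, CH2Cl2/pH 7 buffer, 0 °C
Reagents that add atoms: none
Why: Oxidative PMB ether cleavage with DDQ should free the C13 hydroxyl while the electron-poor enone and enoate and the acetate stay untouched.

**Step 21**
Reactants: 27 7-acetoxy-13-hydroxy-9-senecioyloxylongipin-2-en-1-one
Product: 28 7-acetoxy-13-angeloyloxy-9-senecioyloxylongipin-2-en-1-one (target)
Conditions: angelic acid, 2,4,6-trichlorobenzoyl chloride, Et3N, toluene, rt; then 27, 75 °C
Reagents that add atoms: (Z)-2-methylbut-2-enoic acid (angelic acid), C/C=C(/C)C(O)=O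
Why: Yamaguchi esterification through the mixed anhydride should acylate the neopentyl primary alcohol without Z→E isomerisation of the angeloyl group.

**Compound list**
1 | (1S,4R)-cis-4-acetoxycyclopent-2-en-1-ol | CC(=O)O[C@H]1C=C[C@@H](O)C1 | starting material
2 | 2,2,5-trimethyl-1,3-dioxane-4,6-dione (methyl Meldrum's acid) | CC1C(=O)OC(C)(C)OC1=O | starting material
3 | 5-[(1R,4S)-4-hydroxycyclopent-2-en-1-yl]-2,2,5-trimethyl-1,3-dioxane-4,6-dione | CC1(C)OC(=O)C(C)([C@H]2C=C[C@@H](O)C2)C(=O)O1 | intermediate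
4 | (1S,5R)-4-methyl-3-oxo-2-oxabicyclo[3.2.1]oct-6-ene-4-carboxylic acid (C4 epimers; α-carboxy lactone) | CC1(C(O)=O)C(=O)O[C@@H]2C=C[C@H]1C2 | intermediate (not isolated)
5 | (1S,5R)-4-methyl-2-oxabicyclo[3.2.1]oct-6-en-3-one (C4 epimers) | CC1C(=O)O[C@@H]2C=C[C@H]1C2 | intermediate
6 | (1S,4S,5R)-4-{[(4-methoxybenzyl)oxy]methyl}-4-methyl-2-oxabicyclo[3.2.1]oct-6-en-3-one | COc1ccc(COC[C@@]2(C)C(=O)O[C@@H]3C=C[C@H]2C3)cc1 | intermediate
7 | (2S)-2-[(1R,4S)-4-hydroxycyclopent-2-en-1-yl]-N-methoxy-3-[(4-methoxybenzyl)oxy]-N,2-dimethylpropanamide | COc1ccc(COC[C@@](C)(C(=O)N(C)OC)[C@H]2C=C[C@@H](O)C2)cc1 | intermediate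
8 | (1S,4R)-4-{(2S)-1-[methoxy(methyl)amino]-3-[(4-methoxybenzyl)oxy]-2-methyl-1-oxopropan-2-yl}cyclopent-2-en-1-yl methyl carbonate | COc1ccc(COC[C@@](C)(C(=O)N(C)OC)[C@H]2C=C[C@@H](OC(=O)OC)C2)cc1 | intermediate
9 | (1S,4R)-4-{(2S)-1-[(4-methoxybenzyl)oxy]-2-methyl-3-oxopropan-2-yl}cyclopent-2-en-1-yl methyl carbonate | COc1ccc(COC[C@@](C)(C=O)[C@H]2C=C[C@@H](OC(=O)OC)C2)cc1 | intermediate
10 | S-ethyl 3-oxobutanethioate | CCSC(=O)CC(C)=O | starting material
11 | S-ethyl 3-(trimethylsilyloxy)but-2-enethioate (mono-silyl enol ether) | CCSC(=O)C=C(C)O[Si](C)(C)C | intermediate (not isolated)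
12 | 1-(ethylsulfanyl)-1,3-bis(trimethylsilyloxy)buta-1,3-diene | CCSC(O[Si](C)(C)C)=CC(=C)O[Si](C)(C)C | intermediate
13 | S-ethyl (5R,6S)-5-hydroxy-6-{(1R,4S)-4-[(methoxycarbonyl)oxy]cyclopent-2-en-1-yl}-7-[(4-methoxybenzyl)oxy]-6-methyl-3-oxoheptanethioate | COc1ccc(COC[C@](C)([C@H]2C=C[C@@H](OC(=O)OC)C2)[C@H](O)CC(=O)CC(=O)SCC)cc1 | intermediate
14 | cis-fused bicyclic β-keto thioester: C2=C3 alkene; C7–OH; C9 ketone; C10–H bearing C(O)SEt (C10 epimers/enol); C6 with CH3 and CH2OPMB | COc1ccc(COC[C@]2(C)[C@@H]3CC=C[C@@H]3C(C(=O)SCC)C(=O)C[C@H]2O)cc1 | intermediate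
15 | C10-methylated β-keto thioester: as 14 with quaternary C10 (CH3 cis to H4; C(O)SEt on the cyclopentene side) | COc1ccc(COC[C@]2(C)[C@@H]3CC=C[C@@H]3[C@@](C(=O)SCC)(C)C(=O)C[C@H]2O)cc1 | intermediate
16 | 7-O-acetyl-9-hydroxy thioester (7,9-anti) | COc1ccc(COC[C@]2(C)[C@@H]3CC=C[C@@H]3[C@@](C(=O)SCC)(C)[C@H](O)C[C@H]2OC(C)=O)cc1 | intermediate
17 | 7-O-acetyl-9-O-senecioyl thioester | COc1ccc(COC[C@]2(C)[C@@H]3CC=C[C@@H]3[C@@](C(=O)SCC)(C)[C@H](OC(=O)C=C(C)C)C[C@H]2OC(C)=O)cc1 | intermediate
18 | C11 aldehyde (C10–CHO; C2=C3 alkene) | COc1ccc(COC[C@]2(C)[C@@H]3CC=C[C@@H]3[C@@](C=O)(C)[C@H](OC(=O)C=C(C)C)C[C@H]2OC(C)=O)cc1 | intermediate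
19 | C1 allylic alcohol of 18 (C1 epimers) | COc1ccc(COC[C@]2(C)[C@@H]3C(O)C=C[C@@H]3[C@@](C=O)(C)[C@H](OC(=O)C=C(C)C)C[C@H]2OC(C)=O)cc1 | intermediate
20 | enone aldehyde: C1 ketone conjugated with C2=C3; C11 aldehyde on C10 | COc1ccc(COC[C@]2(C)[C@@H]3C(=O)C=C[C@@H]3[C@@](C=O)(C)[C@H](OC(=O)C=C(C)C)C[C@H]2OC(C)=O)cc1 | intermediate
21 | (E)-N-tosylhydrazone of 20 at C11 | COc1ccc(COC[C@]2(C)[C@@H]3C(=O)C=C[C@@H]3[C@@](/C=N/NS(=O)(=O)c4ccc(C)cc4)(C)[C@H](OC(=O)C=C(C)C)C[C@H]2OC(C)=O)cc1 | intermediate
22 | C11 diazoalkane | COc1ccc(COC[C@]2(C)[C@@H]3C(=O)C=C[C@@H]3[C@@](C=[N+]=[N-])(C)[C@H](OC(=O)C=C(C)C)C[C@H]2OC(C)=O)cc1 | intermediate (not isolated)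
23 | 1-oxidonorbornene C11-diazonium zwitterion (N2 endo) | COc1ccc(COC[C@]2(C)[C@@H]3[C@@]4([O-])C=C[C@@H]3[C@](C)([C@@H]4[N+]#N)[C@H](OC(=O)C=C(C)C)C[C@H]2OC(C)=O)cc1 | intermediate (not isolated)
24 | 13-O-PMB ether of 7-acetoxy-13-hydroxy-9-senecioyloxy-12-norlongipin-2-en-1-one | COc1ccc(COC[C@]2(C)[C@@H]3[C@H]4C(=O)C=C[C@@H]3[C@@]4(C)[C@H](OC(=O)C=C(C)C)C[C@H]2OC(C)=O)cc1 | intermediate
25 | C1 trimethylsilyl enol ether of the 3-methyl ketone (C3 epimers) | COc1ccc(COC[C@]2(C)[C@@H]3[C@H]4C(O[Si](C)(C)C)=CC(C)[C@@H]3[C@@]4(C)[C@H](OC(=O)C=C(C)C)C[C@H]2OC(C)=O)cc1 | intermediate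
26 | 13-O-PMB ether of 7-acetoxy-13-hydroxy-9-senecioyloxylongipin-2-en-1-one | COc1ccc(COC[C@]2(C)[C@@H]3[C@H]4C(=O)C=C(C)[C@@H]3[C@@]4(C)[C@H](OC(=O)C=C(C)C)C[C@H]2OC(C)=O)cc1 | intermediate
27 | 7-acetoxy-13-hydroxy-9-senecioyloxylongipin-2-en-1-one | OC[C@]1(C)[C@@H]2[C@H]3C(=O)C=C(C)[C@@H]2[C@@]3(C)[C@H](OC(=O)C=C(C)C)C[C@H]1OC(C)=O | intermediate
28 | 7-acetoxy-13-angeloyloxy-9-senecioyloxylongipin-2-en-1-one | C/C=C(/C)C(=O)OC[C@]1(C)[C@@H]2[C@H]3C(=O)C=C(C)[C@@H]2[C@@]3(C)[C@H](OC(=O)C=C(C)C)C[C@H]1OC(C)=O | target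

**Count and risks**
Total steps: 21. Longest linear sequence: 20 (steps 1–6 and 8–21; step 7 prepares diene 12).

Steps most likely to fail:

1. Step 17. The diazoalkane may lose N2 to a carbene (C–H insertion, 1,2-shift) before it adds to the weakly electrophilic enone carbonyl, or may form azine. Fallback with known chemistry, from 20 back to 24: a SmI2-mediated intramolecular ketyl–carbonyl (pinacol-type) coupling of the C11 aldehyde with the C1 ketone (SmI2, THF/t-BuOH, −78 °C) should give the bridgehead diol F1, with the C11 hydroxyl endo because the exo site is blocked. Mesylation of the secondary hydroxyl (MsCl, Et3N) gives the endo mesylate F2. KOt-Bu in THF then triggers the semipinacol 1,2-shift of C5, antiperiplanar to the mesylate, and returns 24.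

2. Step 9. The free C7 hydroxyl may attack the π-allyl complex (five-membered cyclic ether) faster than the slow seven-membered C-allylation. Fallback from 13 back to 16, which removes the hydroxyl nucleophile and changes the origin of the C9 configuration: acetylation (Ac2O, DMAP, pyridine) gives the C7 acetate F3. Cyclisation through the silyl enol ether (Pd2(dba)3, dppe, BSA, KOAc cat., THF, 60 °C) gives the bicyclic acetate F4. Methylation (MeI, K2CO3) gives F5. Substrate-controlled reduction of the C9 ketone (NaBH4, MeOH, −40 °C; hydride from the convex face, past the C10 methyl) then gives 16 without the Evans–Tishchenko step.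

3. Step 14. The peroxide–selenium system may oxidise the C11 aldehyde further to the acid, or the allylic hydroxylation may be slow beside it. Fallback from 17 back to 20, with the oxidation done before the aldehyde exists: SeO2/t-BuOOH on thioester 17 gives the C1 allylic alcohol F6. Dess–Martin oxidation gives the enone thioester F7. Fukuyama reduction (Et3SiH, Pd/C, acetone) then gives 20.

**Further compounds**
F1 | step 17 | C1,C11-diol of the 1-hydroxynorbornene skeleton (C11–OH endo) from pinacol-type coupling of 20 | COc1ccc(COC[C@]2(C)[C@@H]3[C@@]4(O)C=C[C@@H]3[C@](C)([C@@H]4O)[C@H](OC(=O)C=C(C)C)C[C@H]2OC(C)=O)cc1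
F2 | step 17 | C11 endo-methanesulfonate of F1 | COc1ccc(COC[C@]2(C)[C@@H]3[C@@]4(O)C=C[C@@H]3[C@](C)([C@@H]4OS(C)(=O)=O)[C@H](OC(=O)C=C(C)C)C[C@H]2OC(C)=O)cc1
F3 | step 9 | C7 acetate of 13 | COc1ccc(COC[C@](C)([C@H]2C=C[C@@H](OC(=O)OC)C2)[C@H](OC(C)=O)CC(=O)CC(=O)SCC)cc1
F4 | step 9 | C7 acetate of 14 (C10 epimers/enol) | COc1ccc(COC[C@]2(C)[C@@H]3CC=C[C@@H]3C(C(=O)SCC)C(=O)C[C@H]2OC(C)=O)cc1
F5 | step 9 | C7 acetate of 15 | COc1ccc(COC[C@]2(C)[C@@H]3CC=C[C@@H]3[C@@](C(=O)SCC)(C)C(=O)C[C@H]2OC(C)=O)cc1
F6 | step 14 | C1 allylic alcohol of thioester 17 (C1 epimers) | COc1ccc(COC[C@]2(C)[C@@H]3C(O)C=C[C@@H]3[C@@](C(=O)SCC)(C)[C@H](OC(=O)C=C(C)C)C[C@H]2OC(C)=O)cc1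
F7 | step 14 | C1 enone of thioester 17 | COc1ccc(COC[C@]2(C)[C@@H]3C(=O)C=C[C@@H]3[C@@](C(=O)SCC)(C)[C@H](OC(=O)C=C(C)C)C[C@H]2OC(C)=O)cc1
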